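Retrosynthesis: both C6–Br bonds are cut first (one back to C6–H, the other back to C6–CO2H), then the lactone bond O1–C5 (exchanged for a C5–Br bond of an open-chain diene diacid), and last the bond between the two carboxyl carbons, which turns the diacid into a catechol.
Enabling feature: C2, C3 (butyl), C4 (Br), C5 and C6, with oxygen on C2 and C5, map onto five neighbouring ring carbons of 3-butyl-4,5-dibromocatechol; the sixth ring carbon becomes a carboxyl on C6 that is later lost as CO2.
Forward: veratrole is butylated by ortho-lithiation, demethylated and dibrominated; peracid cleavage of the catechol ring and lactonisation with loss of bromide then close the only ring, the butenolide.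
Bromodecarboxylation at C6 and one bromination–dehydrobromination complete the dibromomethylidene group.
Stereochemistry: the target has no stereocentre and no stereogenic double bond; the arene fixes where butyl and bromine sit, and the alkene geometry of the intermediates disappears in the last step.

Key step: step 4

Assumption: the target is achiral and C6 carries two identical bromines, so only one stereoisomer exists; 12 and 14 are drawn as the expected Z isomers, and an E isomer would converge on the same target.
Convention: O1 and C2–C6 are the butenolide locants of the target; compounds that supply atoms to a product are numbered, auxiliary reagents appear only in the conditions.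

Step 1
Reactants: 1 veratrole (1,2-dimethoxybenzene); 2 1-bromobutane
Product: 4 1-butyl-2,3-dimethoxybenzene, via aryllithium 3 (not isolated)
Conditions: n-BuLi (1.1 equiv), TMEDA (1.1 equiv), Et2O, 0 °C → rt; then 2, 0 °C → rt
Reagents that add atoms: 1-bromobutane CCCCBr
Why: Directed ortho-metalation places lithium next to a methoxy group of veratrole, and the aryllithium is alkylated by the primary bromide in an SN2 reaction, the usual entry to 3-alkylveratroles.

Step 2
Reactants: 4 1-butyl-2,3-dimethoxybenzene
Product: 5 3-butylbenzene-1,2-diol
Conditions: BBr3 (2.5 equiv), CH2Cl2, −78 °C → rt; H2O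
Reagents that add atoms: none
Why: BBr3 O-demethylation of aryl methyl ethers (Lewis acid complexation, bromide attack on the methyl group, hydrolysis of the aryl borate) is general for veratroles and does not touch the alkyl chain.

Step 3
Reactants: 5 3-butylbenzene-1,2-diol; 6 bromine
Product: 7 3-butyl-4,5-dibromobenzene-1,2-diol
Conditions: Br2 (2.05 equiv), AcOH–CH2Cl2, 0 °C → rt
Reagents that add atoms: bromine BrBr
Why: Electrophilic aromatic bromination should put one bromine para to each hydroxyl (ring positions 4 and 5), as in the conversion of catechol into 4,5-dibromocatechol, because para attack in bromocatechols prevails over ortho attack even at a flanked position, which leaves position 6 free with two equivalents of bromine.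

Step 4
Reactants: 7 3-butyl-4,5-dibromobenzene-1,2-diol; 8 peracetic acid
Product: 12 (Z)-2-(3-bromo-4-butyl-5-oxofuran-2(5H)-ylidene)acetic acid, via o-quinone 9 (not isolated), via muconic anhydride 10 (not isolated), via muconic acid 11 (not isolated)
Conditions: AcOOH (2.1 equiv), Fe(NO3)3 (cat.), AcOH, 15 °C → rt, dark, until peroxide-negative; then NaOAc (2 equiv), 50 °C; dilute HCl work-up
Reagents that add atoms: peracetic acid CC(=O)OO; water O (formed in the flask when 7 is oxidised to 9, it opens anhydride 10)
Why: Peracetic acid dehydrogenates the catechol to o-quinone 9, inserts oxygen between the two carbonyls in a Baeyer–Villiger step to give the seven-membered anhydride 10, and water opens this to the cis,cis-muconic acid 11, whose two cis double bonds are those of the ring. On buffering and warming, the carboxylate on the butyl-bearing carbon adds to the bromo carbon β to the other carboxyl (future C5) and the enolate expels bromide, an addition–elimination that forms O1–C5 and leaves the exocyclic C5=C6 alkene. The closest known chemistry is the iron(III)-assisted peracetic acid cleavage of halocatechols, which gives halomuconic acids and, from 4,5-dihalocatechols, the 3-halo-5-oxofuranylideneacetic acids directly. The butenolide closes in the 5-exo-trig mode, no stereocentre is formed, and the Z alkene (carboxyl on the side of O1) is expected because it keeps the carboxyl away from the C4 bromine. The step needs this carboxyl to close on the bromoacrylate terminus that has no α-substituent, not the other carboxyl on the butyl-substituted terminus; the unsubstituted acceptor is less hindered and more electrophilic, and its closure gives the tetrasubstituted ring alkene and avoids a tetrasubstituted exocyclic alkene pressed against the C4 bromine. Running the oxidation cold and unbuffered, and starting the closure only after the peracid is consumed, should keep the liberated bromide from being oxidised to electrophilic bromine.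

Step 5
Reactants: 12 (Z)-2-(3-bromo-4-butyl-5-oxofuran-2(5H)-ylidene)acetic acid; 13 N-bromosuccinimide
Product: 14 (Z)-4-bromo-5-(bromomethylidene)-3-butylfuran-2(5H)-one
Conditions: NBS (1.1 equiv), Et3N (0.2 equiv), CH2Cl2, 0 °C → rt, dark
Reagents that add atoms: N-bromosuccinimide O=C1CCC(=O)N1Br
Why: In this Hunsdiecker-type bromodecarboxylation of an α,β-unsaturated acid, the carboxylate-bearing enol-lactone alkene takes up Br+ at C6, the cation at C5 is stabilised by O1, and loss of CO2 restores the alkene; the freely rotating intermediate should give the Z bromide, which keeps bromine away from the C4 bromine, and no stereocentre is formed.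

Step 6
Reactants: 14 (Z)-4-bromo-5-(bromomethylidene)-3-butylfuran-2(5H)-one; 6 bromine
Product: 16 4-bromo-3-butyl-5-(dibromomethylidene)furan-2(5H)-one, via tetrabromide 15 (not isolated)
Conditions: Br2 (1.05 equiv), CH2Cl2, 0 °C → rt; then Et3N (1.5 equiv), 0 °C
Reagents that add atoms: bromine BrBr
Why: Bromination–dehydrobromination is the established way to brominate the exocyclic carbon of 5-ylidene-2(5H)-furanones: Br2 adds across the enol-lactone alkene C5=C6 (the ring alkene is tetrasubstituted and electron-poor), and Et3N removes the only β-hydrogen, on C6, with loss of the C5 bromide to give the dibromomethylidene group, which has no E/Z isomers.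

Compound list
1 | veratrole (1,2-dimethoxybenzene) | COc1ccccc1OC | starting material
2 | 1-bromobutane | CCCCBr | starting material
3 | (2,3-dimethoxyphenyl)lithium | COc1cccc([Li])c1OC | intermediate (not isolated)
4 | 1-butyl-2,3-dimethoxybenzene | CCCCc1cccc(OC)c1OC | intermediate
5 | 3-butylbenzene-1,2-diol | CCCCc1cccc(O)c1O | intermediate
6 | bromine | BrBr | starting material
7 | 3-butyl-4,5-dibromobenzene-1,2-diol | CCCCc1c(Br)c(Br)cc(O)c1O | intermediate
8 | peracetic acid | CC(=O)OO | starting material
9 | 3-butyl-4,5-dibromocyclohexa-3,5-diene-1,2-dione (o-quinone) | CCCCC1=C(Br)C(Br)=CC(=O)C1=O | intermediate (not isolated)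
10 | 4,5-dibromo-3-butyloxepine-2,7-dione (muconic anhydride) | CCCCC1=C(Br)C(Br)=CC(=O)OC1=O | intermediate (not isolated)
11 | (2E,4E)-3,4-dibromo-2-butylhexa-2,4-dienedioic acid (the cis,cis-muconic acid; each carboxyl cis to the central C–C bond) | CCCC/C(C(=O)O)=C(Br)/C(Br)=C\C(=O)O | intermediate (not isolated)
12 | (Z)-2-(3-bromo-4-butyl-5-oxofuran-2(5H)-ylidene)acetic acid | CCCCC1=C(Br)/C(=C/C(=O)O)OC1=O | intermediate
13 | N-bromosuccinimide | O=C1CCC(=O)N1Br | starting material
14 | (Z)-4-bromo-5-(bromomethylidene)-3-butylfuran-2(5H)-one | CCCCC1=C(Br)/C(=C/Br)OC1=O | intermediate
15 | 4,5-dibromo-3-butyl-5-(dibromomethyl)furan-2(5H)-one (racemic) | CCCCC1=C(Br)C(Br)(C(Br)Br)OC1=O | intermediate (not isolated)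
16 | 4-bromo-3-butyl-5-(dibromomethylidene)furan-2(5H)-one | CCCCC1=C(Br)C(=C(Br)Br)OC1=O | target

Total step count: 6. Longest linear sequence: 6 steps, from veratrole 1.

Steps most likely to fail

Step 4. The ring may close through the other carboxyl onto the butyl-substituted bromoacrylate terminus, or closure may begin while peracid is still present, so that liberated bromide is oxidised and brominates the material. The fallback sets out from 7 and returns at 12; it tells the two carboxyl ends apart before the ring is closed. Catechol 7 would be oxidised with NaIO4 to the o-quinone 9, now isolated, and this would be ring-expanded with mCPBA in dry CH2Cl2 to the anhydride 10 (Baeyer–Villiger oxidation of an o-quinone). 4-Methoxybenzyl alcohol with catalytic DMAP should open 10 at the carbonyl next to the CH carbon, away from the butyl group, to give the half ester (2E,4E)-3,4-dibromo-2-butyl-6-[(4-methoxybenzyl)oxy]-6-oxohexa-2,4-dienoic acid F1. In F1 only the carboxyl next to the butyl carbon is free. Et3N would close this carboxylate onto the bromoacrylate ester with loss of bromide to give 4-methoxybenzyl (Z)-2-(3-bromo-4-butyl-5-oxofuran-2(5H)-ylidene)acetate F2, and TFA with Et3SiH would cleave the ester to 12.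

Step 5. The electron-poor enol-lactone alkene may take up electrophilic bromine too slowly, so that radical bromination at the allylic CH2 of the butyl chain competes. The fallback sets out from 12 and returns at 14; it replaces the one-flask ipso substitution by addition followed by fragmentation. Bromine (6) in CHCl3 would be added across C5=C6 of the free acid to give the isolable vicinal dibromide 2-bromo-2-(2,3-dibromo-4-butyl-5-oxo-2,5-dihydrofuran-2-yl)acetic acid F3. Et3N in DMF would then bring about the classical decarboxylative elimination of a β-bromo carboxylate, with loss of CO2 and of the C5 bromide, to give 14.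

Step 3. Attack ortho to the unhindered hydroxyl may compete with the para position flanked by the butyl group, and overbromination or oxidation of the catechol by bromine are also possible. The fallback sets out from 1 and returns at 7; it introduces the bromines before the butyl group, so that their positions are fixed by symmetry. Veratrole 1 would be dibrominated with Br2 (2 equiv) in AcOH to 1,2-dibromo-4,5-dimethoxybenzene F4. Magnesiation with TMPMgCl·LiCl at one of the two equivalent C–H bonds flanked by OMe and Br, then addition to butanal, would give racemic 1-(2,3-dibromo-5,6-dimethoxyphenyl)butan-1-ol F5. Ionic hydrogenation with Et3SiH and TFA would reduce the benzylic alcohol to 1,2-dibromo-3-butyl-4,5-dimethoxybenzene F6, and BBr3 would unmask catechol 7.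

Further compounds
F1 | step 4 | (2E,4E)-3,4-dibromo-2-butyl-6-[(4-methoxybenzyl)oxy]-6-oxohexa-2,4-dienoic acid | CCCC/C(C(=O)O)=C(Br)/C(Br)=C\C(=O)OCc1ccc(OC)cc1
F2 | step 4 | 4-methoxybenzyl (Z)-2-(3-bromo-4-butyl-5-oxofuran-2(5H)-ylidene)acetate | CCCCC1=C(Br)/C(=C/C(=O)OCc2ccc(OC)cc2)OC1=O
F3 | step 5 | 2-bromo-2-(2,3-dibromo-4-butyl-5-oxo-2,5-dihydrofuran-2-yl)acetic acid (racemic, relative configuration not needed) | CCCCC1=C(Br)C(Br)(C(Br)C(=O)O)OC1=O
F4 | step 3 | 1,2-dibromo-4,5-dimethoxybenzene | COc1cc(Br)c(Br)cc1OC
F5 | step 3 | 1-(2,3-dibromo-5,6-dimethoxyphenyl)butan-1-ol (racemic) | CCCC(O)c1c(Br)c(Br)cc(OC)c1OC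
F6 | step 3 | 1,2-dibromo-3-butyl-4,5-dimethoxybenzene | CCCCc1c(Br)c(Br)cc(OC)c1OC
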